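The larch run can serve as a clock for this flask, since both carry the same equivalents of D and differ in the charge of J.

| flask | J | D | remark | time |
|---|---|---|---|---|
| larch | 1.2 M | 2 equiv | run made earlier |  |
| flask | 0.84 M | 2.00 equiv |  | 12 h |

larch run (percent of the J charged)

| time / h | J / % | X / % |
|---|---|---|
| 1.00 | 93.5 | 4.4 |
| 2.00 | 84.5 | 15.4 |
| 4.00 | 54.7 | 43.1 |
| 8.00 | 19.8 | 79.9 |
| 15.0 | 3.7 | 92.4 |

(readings scatter by 1 percentage point)

- the numbers in the tables scatter with a standard deviation of 1 percentage point
- steps under discussion: D <-> G; J + D -> X; J + D + X -> 2 X

* share of the J used up at 12 h
* X at 12 h, in percent of the J charged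

1. Follow one J molecule to its fork. It can leave by J + D, or by J + D + X (autocatalysis). At equal equivalents, counted in fractions of the charge, the first door's pace goes with the J charge and the second's with its square.

2. If the second door carries the run, 12 h here equals 5.88 h of the larch run. This time, the flask's time multiplied by the squared ratio of the J charges, is our reduced time. Read between the larch readings, it gives X 60.4%.

3. If the first door carries it, the ratio enters once: 8.40 h, and X 80.6%. The two ways part.

4. To see which one cheats, we compare paces. X gained 4.4% in the first hour, but 28 percentage points in the two hours after 2.00 h. As a rough reading, the second door took 68.2% of the mid-run traffic, so the single-ratio clock cheats. The squared clock errs too, but in two opposite directions: it slows the first door too much, and D passing into G keeps its own time, unchanged by dilution. We commit to X near 60.4%, and we watch the J charge, which enters this clock squared.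

5. The forecast is higher, with 71% used up and X 69.5%, reasoning that “the more dilute flask should run clearly slower”.

The flask gives 60.4% used up and X 60.4%.

    D ⇌ G (K = 3.60, k = 1.90 × 10⁻⁵ /s)
    J + D → X (k = 4.10 × 10⁻⁶ /M/s)
    J + D + X → 2 X (k = 9.20 × 10⁻⁵ /M²/s)

The reduced time of 5.88 h had read X 60.4%, and the flask stands at 60.4%. The neighbouring flask holds the same equivalents and time but charges 1.4 M of J, so its reduced time is 16.3 h, past the last larch reading at 15.0 h. That reading had J 3.7% and X 92.4%, so the clock puts the neighbouring flask slightly further on. At 12.0 h, the neighbouring flask holds J 2.53% and X 97.5%.

The readings come from a simulation with made-up constants, noise included.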